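Labels: ring A carbons are called 1' (bears the depsidone C=O), 2' (ether O), 3' (CH2OH), 4' (OCH3), 5' (H), 6' (CH3); ring B carbons are b1 (ether O), b2 (ester O), b3 (CH3), b4 (OH), b5 (phthalide C=O), b6 (lactol carbon).
Retrosynthesis: the lactol stereocentre is given up first (racemic lactol), the lactol ring is opened to a b5 methyl ester and a b6 acetal, the depsidone is cut at the ester bond between the 1' carbonyl and the b2 oxygen and then at the ether bond between position 2' and the b1 oxygen, and ring B is cut across b4–b5 and b1–b6.
Enabling feature: ring B is hexasubstituted, with oxygens para to each other on b1 and b4, a third oxygen on b2, the methyl on b3, and a carboxyl carbon next to a formyl-level carbon on b5 and b6; a 3-alkoxy-4-methyl-2-siloxyfuran and a 4-oxobut-2-ynoate give exactly this pattern by [4+2] cycloaddition and opening of the oxygen bridge.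
Forward: butenolide, then siloxyfuran, then ring B by cycloaddition and aromatisation; ring A is taken from 3-fluoro-5-methylanisole by two ortho-lithiations; the rings are joined by SNAr at position 2', the seven-membered ring closes by lactonisation, and the five-membered lactol ring closes last on unmasking.
Stereochemistry: the only stereocentre, the (R)-lactol carbon, is set by lipase-catalysed dynamic kinetic acetylation of the interconverting lactol epimers and kept through an enzymatic deacetylation that does not touch its C–O bond.

Key step: step 5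

Assumption: as in any 3-hydroxyphthalide, the lactol carbon can epimerise through the ring-opened formyl acid, so it is set in the last two steps and the target is isolated and stored cold, dry and free of base. Compounds drawn without a stereodescriptor at a stereocentre are racemates.

Step 1
Reactants: 1 diethyl 2-methyl-3-oxobutanedioate (diethyl oxalpropionate)
Product: 4 3-hydroxy-4-methylfuran-2(5H)-one, via aldol adduct 2 (not isolated), via keto lactone ester 3 (not isolated)
Conditions: 37% aq. CH2O, K2CO3 (1 equiv), H2O, 0 °C to rt; then conc. HCl, reflux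
Reagents that add atoms: formaldehyde, C=O
Why: Aldol addition of the single enolisable carbon to formaldehyde, lactonisation of the new hydroxymethyl group onto the oxalyl ester, and acid hydrolysis with decarboxylation of the beta-keto acid form the classical route to alpha-keto-gamma-butyrolactones, which rest as the enol 4.

Step 2
Reactants: 4 3-hydroxy-4-methylfuran-2(5H)-one
Product: 5 3-(benzyloxy)-4-methylfuran-2(5H)-one
Conditions: BnBr, K2CO3, DMF, rt
Reagents that add atoms: benzyl bromide, BrCc1ccccc1
Why: Williamson O-alkylation of the acidic enol should place the benzyl group on oxygen, since carbonate in a dipolar aprotic solvent favours O- over C-alkylation of this delocalised enolate.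

Step 3
Reactants: 5 3-(benzyloxy)-4-methylfuran-2(5H)-one
Product: 6 3-(benzyloxy)-4-methyl-2-[(triisopropylsilyl)oxy]furan
Conditions: TIPSOTf, Et3N, CH2Cl2, 0 °C; used without chromatography
Reagents that add atoms: triisopropylsilyl trifluoromethanesulfonate, CC(C)[Si](OS(=O)(=O)C(F)(F)F)(C(C)C)C(C)C
Why: Soft enolisation (gamma-deprotonation of the butenolide by Et3N and O-silylation of the furanolate by the silyl triflate) is the standard preparation of 2-siloxyfurans, and the triisopropylsilyl group is chosen so that the later aryl silyl ether survives carbonate base.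

Step 4
Reactants: 7 methyl 4-hydroxybut-2-ynoate
Product: 8 methyl 4-oxobut-2-ynoate
Conditions: activated MnO2 (excess), CH2Cl2, rt; filtered and used as a cold solution
Reagents that add atoms: none
Why: MnO2 oxidation of a propargylic alcohol stops at the ynal under neutral conditions, and the filtrate can be used directly so that the sensitive aldehyde is never concentrated.

Step 5
Reactants: 6 3-(benzyloxy)-4-methyl-2-[(triisopropylsilyl)oxy]furan; 8 methyl 4-oxobut-2-ynoate
Product: 10 methyl 4-(benzyloxy)-2-formyl-6-hydroxy-5-methyl-3-[(triisopropylsilyl)oxy]benzoate, via oxanorbornadiene adduct 9 (not isolated)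
Conditions: CH2Cl2, −40 °C to rt, no Lewis acid; kept at rt until the adduct has opened
Reagents that add atoms: none
Why: The electron-rich furan adds across the electron-poor alkyne in a normal-demand [4+2] cycloaddition, which may be asynchronous enough to amount to a vinylogous Mukaiyama–Michael addition through C5 followed by closure at C2, and gives oxanorbornadiene 9; heterolysis of the bridging C–O bond at the siloxy-bearing bridgehead and loss of the proton from the other bridgehead then aromatise it, so that the furan oxygen becomes the b4 hydroxyl and the silyl ether stays on b1. The closest known reaction type is the Diels–Alder reaction of 2-siloxy- and 2-alkoxyfurans with acetylenic esters and ynals, whose adducts open in the flask to para-oxygenated phenols. Ring B, the only ring formed, closes by intermolecular [4+2] cycloaddition that makes the b4–b5 and b1–b6 bonds, after which the oxygen bridge opens. No stereocentre remains, because the two bridgehead centres of racemic 9 are lost on aromatisation. The step needs regioselectivity (b4 joined to the ester-bearing carbon) and chemoselectivity for the alkyne over the formyl carbon: the first should follow from pairing the most nucleophilic furan carbon, C5 (vinylogous to the siloxy group and supported by the 4-methyl group), with the alkyne carbon beta to the formyl group, the stronger of the two acceptors, and the second from working without a Lewis acid. The three oxygens of ring B emerge differentiated as silyl ether (b1), benzyl ether (b2) and chelated free phenol (b4), which the later ether and lactone closures require.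

Step 6
Reactants: 10 methyl 4-(benzyloxy)-2-formyl-6-hydroxy-5-methyl-3-[(triisopropylsilyl)oxy]benzoate
Product: 11 methyl 4-(benzyloxy)-2-(dimethoxymethyl)-6-hydroxy-5-methyl-3-[(triisopropylsilyl)oxy]benzoate
Conditions: HC(OMe)3, camphorsulfonic acid (cat.), MeOH, 50 °C
Reagents that add atoms: trimethyl orthoformate, COC(OC)OC; methanol, CO
Why: Acid-catalysed acetalisation driven by the orthoformate masks the b6 aldehyde against the later hydride reduction, while the aryl silyl ether, the methyl ester and the chelated phenol are inert to catalytic acid.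

Step 7
Reactants: 11 methyl 4-(benzyloxy)-2-(dimethoxymethyl)-6-hydroxy-5-methyl-3-[(triisopropylsilyl)oxy]benzoate
Product: 12 methyl 2,4-bis(benzyloxy)-6-(dimethoxymethyl)-3-methyl-5-[(triisopropylsilyl)oxy]benzoate
Conditions: BnBr, K2CO3, Bu4NI (cat.), acetone, reflux
Reagents that add atoms: benzyl bromide, BrCc1ccccc1
Why: Williamson etherification of the only free phenol keeps b4–OH out of the diaryl ether formation, and the new benzyl group leaves later together with the other two in one hydrogenolysis.

Step 8
Reactants: 13 1-fluoro-3-methoxy-5-methylbenzene (3-fluoro-5-methylanisole)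
Product: 14 2-fluoro-6-methoxy-4-methylbenzaldehyde
Conditions: n-BuLi, THF, −78 °C; DMF; then 1 M HCl
Reagents that add atoms: N,N-dimethylformamide, CN(C)C=O
Why: Directed ortho-metalation removes the proton flanked by fluorine and methoxy, the most acidic one, and formylation of the aryllithium with DMF installs the carbon that becomes the 3' hydroxymethyl carbon of ring A.

Step 9
Reactants: 14 2-fluoro-6-methoxy-4-methylbenzaldehyde
Product: 15 2-(dimethoxymethyl)-1-fluoro-3-methoxy-5-methylbenzene
Conditions: HC(OMe)3, TsOH·H2O (cat.), MeOH, rt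
Reagents that add atoms: trimethyl orthoformate, COC(OC)OC; methanol, CO
Why: Acid-catalysed acetalisation protects the aldehyde against the second organolithium step.

Step 10
Reactants: 15 2-(dimethoxymethyl)-1-fluoro-3-methoxy-5-methylbenzene
Product: 17 benzyl 2-fluoro-3-formyl-4-methoxy-6-methylbenzoate, via acetal ester 16 (not isolated)
Conditions: s-BuLi, PMDTA, THF, −78 °C; cannulated into ClCO2Bn, THF, −78 °C; then 1 M HCl, THF, rt
Reagents that add atoms: benzyl chloroformate, O=C(Cl)OCc1ccccc1; water, O
Why: Fluorine-directed ortho-lithiation with a triamine-complexed base, which follows C–H acidity and not methoxy coordination, should metalate the one remaining position next to fluorine; inverse addition to the chloroformate then gives the ester, and the acidic work-up hydrolyses the acetal.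

Step 11
Reactants: 12 methyl 2,4-bis(benzyloxy)-6-(dimethoxymethyl)-3-methyl-5-[(triisopropylsilyl)oxy]benzoate; 17 benzyl 2-fluoro-3-formyl-4-methoxy-6-methylbenzoate
Product: 19 methyl 2,4-bis(benzyloxy)-5-{2-[(benzyloxy)carbonyl]-6-formyl-5-methoxy-3-methylphenoxy}-6-(dimethoxymethyl)-3-methylbenzoate, via caesium phenoxide 18 (not isolated)
Conditions: CsF, DMF, 80 °C
Reagents that add atoms: none
Why: In this fluoride-triggered nucleophilic aromatic substitution (addition–elimination), CsF frees the b1 phenoxide from its silyl ether, the phenoxide displaces the fluoride at position 2' of ring A, which is activated by the ortho formyl and ortho ester groups, and the fluoride set free carries the desilylation on; SNAr should tolerate four ortho substituents better than a metal-catalysed coupling.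

Step 12
Reactants: 19 the diaryl ether aldehyde of step 11
Product: 20 methyl 2,4-bis(benzyloxy)-5-{2-[(benzyloxy)carbonyl]-6-(hydroxymethyl)-5-methoxy-3-methylphenoxy}-6-(dimethoxymethyl)-3-methylbenzoate
Conditions: NaBH4, THF/MeOH, 0 °C
Reagents that add atoms: none
Why: Borohydride reduction takes the aldehyde at position 3' of ring A, which has done its work as activating group, to the hydroxymethyl group of the target and leaves both esters and the acetal untouched.

Step 13
Reactants: 20 the benzylic alcohol of step 12
Product: 21 methyl 2,4-bis(benzyloxy)-5-{2-[(benzyloxy)carbonyl]-6-{[(tert-butyldimethylsilyl)oxy]methyl}-5-methoxy-3-methylphenoxy}-6-(dimethoxymethyl)-3-methylbenzoate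
Conditions: TBSCl, imidazole, DMF, rt
Reagents that add atoms: tert-butyldimethylsilyl chloride, CC(C)(C)[Si](C)(C)Cl
Why: Imidazole-promoted silylation protects the primary alcohol so that it cannot compete as a nucleophile in the lactonisation.

Step 14
Reactants: 21 the silyl ether of step 13
Product: 22 3-{[(tert-butyldimethylsilyl)oxy]methyl}-2-[2-(dimethoxymethyl)-4,6-dihydroxy-3-(methoxycarbonyl)-5-methylphenoxy]-4-methoxy-6-methylbenzoic acid
Conditions: H2 (1 atm), Pd/C, EtOAc (dry), rt; used at once
Reagents that add atoms: none
Why: Catalytic hydrogenolysis cleaves the benzyl ester at position 1' of ring A and the benzyl ethers at b2 and b4 in one operation, while the acetal, the methyl ester and the hindered benzylic silyl ether should persist under neutral conditions.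

Step 15
Reactants: 22 the hydroxy acid of step 14
Product: 23 methyl 4-{[(tert-butyldimethylsilyl)oxy]methyl}-6-(dimethoxymethyl)-8-hydroxy-3-methoxy-1,9-dimethyl-11-oxo-11H-dibenzo[b,e][1,4]dioxepine-7-carboxylate (depsidone: lactone from the 1' carboxyl to the b2 oxygen and ether from position 2' to the b1 oxygen; CH2OTBS at position 3', b4 OH, b5 CO2CH3, b6 CH(OCH3)2)
Conditions: DCC, DMAP (cat.), CH2Cl2 (0.005 M), 0 °C to rt
Reagents that add atoms: none
Why: Steglich-type carbodiimide lactonisation at high dilution closes the seven-membered ring, because only b2–OH can reach the 1' carboxylic acid intramolecularly and b4–OH is hindered and hydrogen-bonded to its neighbouring ester.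

Step 16
Reactants: 23 the depsidone acetal ester of step 15
Product: 25 racemic 1,4-dihydroxy-11-(hydroxymethyl)-10-methoxy-5,8-dimethyl-1H-isobenzofuro[4,5-b][1,4]benzodioxepine-3,7-dione (racemic lactol), via formyl ester 24 (not isolated)
Conditions: 1 M HCl, THF, 40 °C; then aq. LiOH (3 equiv), THF/H2O, 0 °C, 5–10 min; then 1 M HCl to pH 2
Reagents that add atoms: water, O; lithium hydroxide, [Li+].[OH-]
Why: Acid hydrolysis frees the b6 aldehyde and the primary alcohol, and then intramolecular nucleophilic catalysis (hydroxide adds to the ortho formyl group and the hydrate anion attacks the neighbouring methyl ester) should cleave this ester much faster than the doubly ortho-substituted depsidone ester, so that acidification closes the hydroxyphthalide ring.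

Step 17
Reactants: 25 racemic lactol
Product: 26 (R)-diacetate: the depsidone of 25 with an acetoxy group on the (R)-configured lactol carbon and CH2OAc at position 3' of ring A, b4–OH free
Conditions: Burkholderia cepacia lipase (immobilised), vinyl acetate, Et3N (0.1 equiv), THF/toluene, 35 °C
Reagents that add atoms: vinyl acetate, C=COC(C)=O
Why: In this lipase-catalysed acylative dynamic kinetic resolution the lactol epimers interconvert through the ring-opened formyl acid under amine catalysis while the enzyme acetylates one of them, expected to be the (R)-lactol, so that all material should funnel into the configurationally stable (R)-acetate; the primary alcohol is acetylated as well and the hindered chelated phenol is not.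

Step 18
Reactants: 26 (R)-diacetate
Product: 27 (R)-cryptostictic acid, (1R)-1,4-dihydroxy-11-(hydroxymethyl)-10-methoxy-5,8-dimethyl-1H-isobenzofuro[4,5-b][1,4]benzodioxepine-3,7-dione
Conditions: Burkholderia cepacia lipase (immobilised), n-BuOH, t-BuOMe (dry), 4 °C; filtered and evaporated cold
Reagents that add atoms: none
Why: Lipase-catalysed alcoholysis (transesterification to n-butanol) cleaves both acetates at the acyl carbon, so the C–O bond of the stereocentre is not touched and the (R) configuration is retained, and the absence of base and water at low temperature should suppress ring-opening of the liberated lactol.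

Compound list
1 | diethyl 2-methyl-3-oxobutanedioate (diethyl oxalpropionate) | CCOC(=O)C(C)C(=O)C(=O)OCC | starting material
2 | diethyl 2-(hydroxymethyl)-2-methyl-3-oxobutanedioate (racemic) | CCOC(=O)C(C)(CO)C(=O)C(=O)OCC | intermediate (not isolated)
3 | ethyl 3-methyl-4,5-dioxooxolane-3-carboxylate (racemic) | CCOC(=O)C1(C)COC(=O)C1=O | intermediate (not isolated)
4 | 3-hydroxy-4-methylfuran-2(5H)-one | CC1=C(O)C(=O)OC1 | intermediate
5 | 3-(benzyloxy)-4-methylfuran-2(5H)-one | CC1=C(OCc2ccccc2)C(=O)OC1 | intermediate
6 | 3-(benzyloxy)-4-methyl-2-[(triisopropylsilyl)oxy]furan | Cc1coc(O[Si](C(C)C)(C(C)C)C(C)C)c1OCc1ccccc1 | intermediate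
7 | methyl 4-hydroxybut-2-ynoate | COC(=O)C#CCO | starting material
8 | methyl 4-oxobut-2-ynoate | COC(=O)C#CC=O | intermediate
9 | methyl 5-(benzyloxy)-3-formyl-6-methyl-4-[(triisopropylsilyl)oxy]-7-oxabicyclo[2.2.1]hepta-2,5-diene-2-carboxylate (racemic) | COC(=O)C1=C(C=O)C2(O[Si](C(C)C)(C(C)C)C(C)C)OC1C(C)=C2OCc1ccccc1 | intermediate (not isolated)
10 | methyl 4-(benzyloxy)-2-formyl-6-hydroxy-5-methyl-3-[(triisopropylsilyl)oxy]benzoate | COC(=O)c1c(O)c(C)c(OCc2ccccc2)c(O[Si](C(C)C)(C(C)C)C(C)C)c1C=O | intermediate
11 | methyl 4-(benzyloxy)-2-(dimethoxymethyl)-6-hydroxy-5-methyl-3-[(triisopropylsilyl)oxy]benzoate | COC(=O)c1c(O)c(C)c(OCc2ccccc2)c(O[Si](C(C)C)(C(C)C)C(C)C)c1C(OC)OC | intermediate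
12 | methyl 2,4-bis(benzyloxy)-6-(dimethoxymethyl)-3-methyl-5-[(triisopropylsilyl)oxy]benzoate | COC(=O)c1c(OCc2ccccc2)c(C)c(OCc2ccccc2)c(O[Si](C(C)C)(C(C)C)C(C)C)c1C(OC)OC | intermediate
13 | 1-fluoro-3-methoxy-5-methylbenzene (3-fluoro-5-methylanisole) | COc1cc(C)cc(F)c1 | starting material
14 | 2-fluoro-6-methoxy-4-methylbenzaldehyde | COc1cc(C)cc(F)c1C=O | intermediate
15 | 2-(dimethoxymethyl)-1-fluoro-3-methoxy-5-methylbenzene | COc1cc(C)cc(F)c1C(OC)OC | intermediate
16 | benzyl 3-(dimethoxymethyl)-2-fluoro-4-methoxy-6-methylbenzoate | COc1cc(C)c(C(=O)OCc2ccccc2)c(F)c1C(OC)OC | intermediate (not isolated)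
17 | benzyl 2-fluoro-3-formyl-4-methoxy-6-methylbenzoate | COc1cc(C)c(C(=O)OCc2ccccc2)c(F)c1C=O | intermediate
18 | caesium 2,4-bis(benzyloxy)-6-(dimethoxymethyl)-5-(methoxycarbonyl)-3-methylphenolate | COC(=O)c1c(OCc2ccccc2)c(C)c(OCc2ccccc2)c([O-])c1C(OC)OC.[Cs+] | intermediate (not isolated)
19 | methyl 2,4-bis(benzyloxy)-5-{2-[(benzyloxy)carbonyl]-6-formyl-5-methoxy-3-methylphenoxy}-6-(dimethoxymethyl)-3-methylbenzoate | COC(=O)c1c(OCc2ccccc2)c(C)c(OCc2ccccc2)c(Oc2c(C=O)c(OC)cc(C)c2C(=O)OCc2ccccc2)c1C(OC)OC | intermediate
20 | methyl 2,4-bis(benzyloxy)-5-{2-[(benzyloxy)carbonyl]-6-(hydroxymethyl)-5-methoxy-3-methylphenoxy}-6-(dimethoxymethyl)-3-methylbenzoate | COC(=O)c1c(OCc2ccccc2)c(C)c(OCc2ccccc2)c(Oc2c(CO)c(OC)cc(C)c2C(=O)OCc2ccccc2)c1C(OC)OC | intermediate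
21 | methyl 2,4-bis(benzyloxy)-5-{2-[(benzyloxy)carbonyl]-6-{[(tert-butyldimethylsilyl)oxy]methyl}-5-methoxy-3-methylphenoxy}-6-(dimethoxymethyl)-3-methylbenzoate | COC(=O)c1c(OCc2ccccc2)c(C)c(OCc2ccccc2)c(Oc2c(CO[Si](C)(C)C(C)(C)C)c(OC)cc(C)c2C(=O)OCc2ccccc2)c1C(OC)OC | intermediate
22 | 3-{[(tert-butyldimethylsilyl)oxy]methyl}-2-[2-(dimethoxymethyl)-4,6-dihydroxy-3-(methoxycarbonyl)-5-methylphenoxy]-4-methoxy-6-methylbenzoic acid | COC(=O)c1c(O)c(C)c(O)c(Oc2c(CO[Si](C)(C)C(C)(C)C)c(OC)cc(C)c2C(=O)O)c1C(OC)OC | intermediate
23 | methyl 4-{[(tert-butyldimethylsilyl)oxy]methyl}-6-(dimethoxymethyl)-8-hydroxy-3-methoxy-1,9-dimethyl-11-oxo-11H-dibenzo[b,e][1,4]dioxepine-7-carboxylate | COc1cc(C)c2c(c1CO[Si](C)(C)C(C)(C)C)Oc1c(c(C)c(O)c(C(=O)OC)c1C(OC)OC)OC2=O | intermediate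
24 | methyl 6-formyl-8-hydroxy-4-(hydroxymethyl)-3-methoxy-1,9-dimethyl-11-oxo-11H-dibenzo[b,e][1,4]dioxepine-7-carboxylate | COc1cc(C)c2c(c1CO)Oc1c(c(C)c(O)c(C(=O)OC)c1C=O)OC2=O | intermediate (not isolated)
25 | racemic 1,4-dihydroxy-11-(hydroxymethyl)-10-methoxy-5,8-dimethyl-1H-isobenzofuro[4,5-b][1,4]benzodioxepine-3,7-dione (racemic lactol) | COc1cc(C)c2c(c1CO)Oc1c(c(C)c(O)c3c1C(O)OC3=O)OC2=O | intermediate
26 | (R)-diacetate: [(1R)-1-acetoxy-4-hydroxy-10-methoxy-5,8-dimethyl-3,7-dioxo-1H-isobenzofuro[4,5-b][1,4]benzodioxepin-11-yl]methyl acetate | COc1cc(C)c2c(c1COC(C)=O)Oc1c(c(C)c(O)c3c1[C@H](OC(C)=O)OC3=O)OC2=O | intermediate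
27 | (R)-cryptostictic acid, (1R)-1,4-dihydroxy-11-(hydroxymethyl)-10-methoxy-5,8-dimethyl-1H-isobenzofuro[4,5-b][1,4]benzodioxepine-3,7-dione | COc1cc(C)c2c(c1CO)Oc1c(c(C)c(O)c3c1[C@H](O)OC3=O)OC2=O | target

Total step count: 18
Longest linear sequence: 14 steps (steps 1–3, 5–7 and 11–18, from compound 1)

Steps most likely to fail

Step 5. The siloxyfuran may add through C5 to the formyl carbon (a vinylogous aldol-type 1,2-addition) instead of the alkyne, the ynal may oligomerise before it is consumed, or the regiocontrol may be incomplete. The fallback sets out from furan 6 and replaces the aldehyde by a thioester, which cannot undergo 1,2-addition without a catalyst and is still the stronger of the two acceptors, although by a smaller margin. The dienophile methyl 4-(ethylsulfanyl)-4-oxobut-2-ynoate F1 would be made from commercial methyl propiolate (LiN(SiMe3)2, THF, −78 °C, then S-ethyl chlorothioformate). Its cycloaddition with 6 under the conditions of step 5 should pass through the oxanorbornadiene thioester methyl 5-(benzyloxy)-3-[(ethylsulfanyl)carbonyl]-6-methyl-4-[(triisopropylsilyl)oxy]-7-oxabicyclo[2.2.1]hepta-2,5-diene-2-carboxylate F2 and give, after opening, methyl 4-(benzyloxy)-2-[(ethylsulfanyl)carbonyl]-6-hydroxy-5-methyl-3-[(triisopropylsilyl)oxy]benzoate F3. A Fukuyama reduction (Et3SiH, Pd/C, acetone, rt) would then take the thioester to the aldehyde, and the route is rejoined at compound 10.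

Step 17. The enzyme may accept the crowded lactol poorly, or acetylate it with the opposite sense or with low selectivity. The fallback sets out from racemic lactol 25 and uses a non-enzymatic acylative dynamic kinetic resolution: acetic anhydride, i-Pr2NEt and a chiral nucleophilic acyl-transfer catalyst of the bicyclic imidazole type (both antipodes are accessible, so the (R)-acetate can be chosen), toluene, −20 °C. It comes back to the route at compound 26 and makes no compound outside the list (F0).

Step 18. The freed lactol may lose configurational purity through ring-chain tautomerism if the deacetylation is slow, or the crowded lactol acetate may be cleaved incompletely. The fallback sets out from racemic lactol 25 and changes the acyl group to one that is removed by hydrogenolysis. Acylative dynamic kinetic resolution with dibenzyl dicarbonate and the chiral acyl-transfer catalyst named above should give the bis(benzyl carbonate) benzyl [(1S)-11-({[(benzyloxy)carbonyl]oxy}methyl)-4-hydroxy-10-methoxy-5,8-dimethyl-3,7-dioxo-1H-isobenzofuro[4,5-b][1,4]benzodioxepin-1-yl] carbonate F4. Its descriptor is S only because the carbonate oxygen outranks the ring oxygen; the spatial arrangement is that of 27. Hydrogenolysis (H2, Pd/C, EtOAc, 0 °C) would cleave the two O-benzyl bonds to the bis(carbonic acid half-ester) F5, which loses carbon dioxide under neutral conditions without passing through a lactol alkoxide, and the route ends at compound 27.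

Further compounds
F1 | step 5 | methyl 4-(ethylsulfanyl)-4-oxobut-2-ynoate | CCSC(=O)C#CC(=O)OC
F2 | step 5 | methyl 5-(benzyloxy)-3-[(ethylsulfanyl)carbonyl]-6-methyl-4-[(triisopropylsilyl)oxy]-7-oxabicyclo[2.2.1]hepta-2,5-diene-2-carboxylate (racemic, not isolated) | COC(=O)C1=C(C(=O)SCC)C2(O[Si](C(C)C)(C(C)C)C(C)C)OC1C(C)=C2OCc1ccccc1
F3 | step 5 | methyl 4-(benzyloxy)-2-[(ethylsulfanyl)carbonyl]-6-hydroxy-5-methyl-3-[(triisopropylsilyl)oxy]benzoate | COC(=O)c1c(O)c(C)c(OCc2ccccc2)c(O[Si](C(C)C)(C(C)C)C(C)C)c1C(=O)SCC
F0 | step 17 | none | none
F4 | step 18 | benzyl [(1S)-11-({[(benzyloxy)carbonyl]oxy}methyl)-4-hydroxy-10-methoxy-5,8-dimethyl-3,7-dioxo-1H-isobenzofuro[4,5-b][1,4]benzodioxepin-1-yl] carbonate | COc1cc(C)c2c(c1COC(=O)OCc1ccccc1)Oc1c(c(C)c(O)c3c1[C@H](OC(=O)OCc1ccccc1)OC3=O)OC2=O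
F5 | step 18 | bis(carbonic acid half-ester) of 27 at the lactol oxygen and at the hydroxymethyl oxygen of ring A (not isolated) | COc1cc(C)c2c(c1COC(=O)O)Oc1c(c(C)c(O)c3c1[C@H](OC(=O)O)OC3=O)OC2=O
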